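The runs come from a simulation from invented constants.

The 3 questions ask for one length per flask and for the longer of the two; watch how much D each growing chain has met.

| flask | D | Q | remark | time |
|---|---|---|---|---|
| elm | 0.029 M (fed, over 80 min) | 0.75 mM | run made earlier |  |
| cedar | 0.029 M (fed, over 80 min) | 3 mM | run made earlier |  |
| ash | 0.058 M (fed, over 80 min) | 1.5 mM | run made earlier |  |
| winter | 0.029 M (fed, over 80 min) | 1.5 mM |  | 80 min |
| autumn | 0.029 M (fed, over 40 min) | 1.5 mM |  | 80 min |

- elm (time / min: L / %, D / %): 5.00: 0, 6; 15.0: 0, 21; 30.0: 1, 36; 40.0: 3, 48; 60.0: 3, 72; 80.0: 5, 92
- cedar (time / min: L / %, D / %): 5.00: 0, 8; 15.0: 2, 17; 30.0: 5, 35; 40.0: 4, 47; 60.0: 11, 64; 80.0: 19, 77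
- ash (time / min: L / %, D / %): 6.00: 1, 8; 12.0: 0, 14; 25.0: 0, 30; 40.0: 5, 47; 80.0: 16, 85

(standard deviation of a reading: 1.5 percentage points)

- which of the two ends with the longer chains by the average number of monomer units in a chain (chains begun, living or dead) ("neither" if they lie within 10 %) (winter / autumn / neither)
- average number of monomer units in a chain (chains begun, living or dead) at the end, winter
- average number of monomer units in a chain (chains begun, living or dead) at the end, autumn

- the average divides the monomer in chains by the number of chains begun, living and dead together
- the numbers in the tables scatter with a standard deviation of 1.5 percentage points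
- the earlier runs do not show the number of chains; that part of a forecast is a guess
- percentages count the whole charge, also what has not yet gone in

Count [D] as fed, though that overcounts: at 80.0 min elm still shows 92 % of its charge as D and cedar 77 %. Then take the exposure, the time integral of [D]: winter's steady rise gives 1.16 M·min, and autumn's shorter rise and level stretch give 1.74 M·min.

Now solve two extreme flasks, with chains that keep growing. In the first, every Q begins a chain at once: the number of chains is fixed, L rises with exposure, and length is proportional to exposure. In the second, Q begins chains slowly: chains rise with exposure, L with its square, and length is again proportional to exposure. At both ends autumn over winter is 1.50, so expect autumn longer, beyond the margin.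

For the size, read L at the end of the feed. Elm and cedar give a geometric mean of 9.75 % for winter's Q. Take one chain from each Q at most; then this scattered reading puts an estimated floor of 1.88 under winter's length. Cedar's L rises by a reading of 4.75 from 40.0 min to 80.0 min, while exposure rises 4.00-fold, which points toward the first extreme. Commit to a length just above that floor for winter and just above 2.82 for autumn.

The forecast differs in size: it says autumn, with 6.8 for winter and 9.6 for autumn, and warns “The chain count is inferred, so this is uncertain.” The flask gives autumn, with 3.35 for winter and 4.54 for autumn.

    L + G → D + G, rate k1*[G] as long as [L] is above zero (k = 2.10 × 10⁻⁴ s⁻¹)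
    D + Q → G + L (k = 0.0220 M⁻¹ s⁻¹)
    2 G → Z (k = 0.200 M⁻¹ s⁻¹)
    D + G → L + G, rate k4*[G]*[D] (k = 0.0900 M⁻¹ s⁻¹)

In winter at 80.0 min, growth (propagation) uses D 8.0 times as fast as starts do. At 62.3 min in winter, the half-life of D is 190 min by growth against 14 h by starts. Autumn over winter comes to 1.36, against the exposure ratio of 1.50. Take winter with 0.12 M of D: its exposure is 4.80 M·min, and scaling winter's length by exposure gives 13.9, while that flask gives 11.9.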